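The three bonds at the benzylic carbon on C6 of the aromatic ring (ring A) of the chromanone are disconnected together. Because this carbon sits ortho to the C5 phenol oxygen, it is the exocyclic carbon of an ortho-quinone methide (O=C5, C6=CH). In one operation, pentylmagnesium bromide, an O-Boc salicylaldehyde and a chiral vinyl ether form the C–pentyl bond, the C–CH2 bond and the O5–acetal bond, closing a dihydropyran ring and setting the (R) benzylic centre. The precursor is the cis-(2S,3R)-2,3-dimethylchromanone carrying C5-OBoc, C6-CHO and a C7 1,1-dimethylallyl ether, with C8 free for a later Claisen shift.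

Key step: step 10

Assumption: by analogy with alkaloid-catalysed closures of related ortho-hydroxyaryl tiglyl ketones, quinidine is taken to give the (2S,3R)-cis chromanone (quinine its antipode); the vinyl ether is taken to react s-trans and endo on the face remote from the phenyl group, which for the (R) benzylic centre (CH2CO2H outranks pentyl) calls for the (1S,2R)-auxiliary, whereas the (1R,2S) enantiomer would deliver the (S) centre.

Step 1
Reactants: 1 phloroglucinol; 2 tigloyl chloride
Product: 3 (E)-2-methyl-1-(2,4,6-trihydroxyphenyl)but-2-en-1-one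
Conditions: AlCl3 (3.5 equiv), PhNO2, 0 °C to rt; ice/1 M HCl
Reagents that add atoms: none
Why: Friedel–Crafts C-acylation of the symmetrical triol, whose three ring positions are equivalent so that only one ketone can form; the E-alkene is kept and the low temperature should hold back Lewis-acid closure to racemic chromanone.

Step 2
Reactants: 3
Product: 4 (2S,3R)-5,7-dihydroxy-2,3-dimethylchroman-4-one
Conditions: quinidine (10 mol %), PhCl, rt
Reagents that add atoms: none
Why: Cinchona-alkaloid-catalysed intramolecular oxa-Michael addition (6-endo-trig; the two ortho phenols are equivalent), in which the alkaloid-bound phenol adds to one face of the enone to set C2 as (S) and kinetic protonation of the enol inside the ion pair sets C3 as (R), giving the cis isomer.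

Step 3
Reactants: 4
Product: 5 (2S,3R)-5-hydroxy-2,3-dimethyl-7-(triisopropylsilyloxy)chroman-4-one
Conditions: TIPSCl (1.05 equiv), imidazole (2 equiv), CH2Cl2, 0 °C
Reagents that add atoms: chlorotriisopropylsilane, CC(C)[Si](Cl)(C(C)C)C(C)C
Why: Chemoselective O-silylation of the unchelated, more acidic C7 phenol (C5-OH is tied up in the hydrogen bond to C4=O), which leaves C5-OH as the only directing phenol for the formylation and does not disturb C3.

Step 4
Reactants: 5
Product: 7 (2S,3R)-6-formyl-5-hydroxy-2,3-dimethyl-7-(triisopropylsilyloxy)chroman-4-one, via chloro(methoxy)methyl arene 6 (not isolated)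
Conditions: TiCl4 (2.2 equiv), CH2Cl2, −78 °C; Cl2CHOMe (1.2 equiv), −78 to 0 °C; H2O
Reagents that add atoms: dichloromethyl methyl ether, COC(Cl)Cl; water, O
Why: Rieche formylation, in which the titanium phenoxide formed at O5 delivers the chloro(methoxy)methyl cation to its only free ortho position, C6, rather than to C8; the base-free medium spares the epimerisable C3 centre (an amine and magnesium-salt formylation would enolise it) and water hydrolyses chloro ether 6 to the aldehyde.

Step 5
Reactants: 7
Product: 8 (2S,3R)-6-formyl-5,7-dihydroxy-2,3-dimethylchroman-4-one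
Conditions: TBAF (1.1 equiv), AcOH (1.5 equiv), THF, 0 °C
Reagents that add atoms: none
Why: Fluoride-induced cleavage of the aryl silyl ether, easy here because the C7 phenoxide is stabilised by the ortho formyl and para acyl groups; acetic acid buffers the mixture so that no basic fluoride or phenoxide can epimerise C3.

Step 6
Reactants: 9 2-methylbut-3-en-2-ol
Product: 11 tert-butyl 2-methylbut-3-en-2-yl carbonate, via lithium alkoxide 10 (not isolated)
Conditions: n-BuLi (1.0 equiv), THF, −78 °C; Boc2O (1.05 equiv), −78 °C to rt; H2O
Reagents that add atoms: di-tert-butyl dicarbonate, CC(C)(C)OC(=O)OC(=O)OC(C)(C)C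
Why: O-acylation of the lithium alkoxide of a tertiary allylic alcohol with Boc2O, the standard access to this allylic carbonate.

Step 7
Reactants: 8; 11
Product: 12 (2S,3R)-6-formyl-5-hydroxy-2,3-dimethyl-7-(2-methylbut-3-en-2-yloxy)chroman-4-one
Conditions: Pd(PPh3)4 (5 mol %), 11 (1.3 equiv), THF, 0 °C
Reagents that add atoms: none
Why: Tsuji–Trost O-allylation under neutral conditions: zerovalent palladium ionises 11 to a 1,1-dimethylallyl palladium cation and tert-butoxide (after loss of CO2), which deprotonates the more accessible C7 phenol (C5-OH is doubly chelated between C4=O and CHO), and the phenoxide attacks the more substituted allyl terminus to give the tertiary ether kinetically; the acid- and heat-sensitive ether is thus installed only after the formylation.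

Step 8
Reactants: 12
Product: 13 (2S,3R)-5-(tert-butoxycarbonyloxy)-6-formyl-2,3-dimethyl-7-(2-methylbut-3-en-2-yloxy)chroman-4-one
Conditions: Boc2O (1.5 equiv), DMAP (10 mol %), CH2Cl2, 0 °C to rt
Reagents that add atoms: di-tert-butyl dicarbonate, CC(C)(C)OC(=O)OC(=O)OC(C)(C)C
Why: DMAP-catalysed acylation of the remaining chelated C5 phenol with Boc2O without stoichiometric base, giving the O-Boc salicylaldehyde that triggers the cascade.

Step 9
Reactants: 14 (1S,2R)-trans-2-phenylcyclohexanol
Product: 15 (1S,2R)-trans-2-phenylcyclohexyl vinyl ether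
Conditions: ethyl vinyl ether (solvent), Hg(OAc)2 (10 mol %), reflux
Reagents that add atoms: ethyl vinyl ether, C=COCC
Why: Hg(OAc)2-catalysed transvinylation (reversible alkoxymercuration with loss of ethanol, driven by the excess of ethyl vinyl ether); the carbinol C–O bond is not broken, so both stereocentres of the auxiliary are retained.

Step 10
Reactants: 13; 16 pentylmagnesium bromide; 15
Product: 20 (2R,4R)-cis cycloadduct: dihydropyran acetal O5–CH(OR*)–CH2–CH(pentyl)–C6 on the (2S,3R)-chromanone (R* = (1S,2R)-trans-2-phenylcyclohexyl; C7 ether intact), via bromomagnesium alkoxide 17 (not isolated), via bromomagnesium phenoxide 18 (not isolated), via ortho-quinone methide 19 (not isolated)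
Conditions: 15 (3 equiv), Et2O/PhMe, −78 °C; 16 (1.05 equiv), −78 °C to rt; pH 7 phosphate buffer
Reagents that add atoms: none
Why: PentylMgBr adds to the C6 aldehyde (far more electrophilic than the hindered, doubly oxygen-conjugated C4 ketone) to give alkoxide 17, the Boc group migrates from O5 to the benzylic oxygen through a six-membered transition state (18), and the magnesium phenoxide expels tert-butyl carbonate to unveil the (E)-ortho-quinone methide 19 (O=C5–C6=CH–pentyl). This is the known alkoxide-triggered generation of ortho-quinone methides from O-Boc salicylaldehydes and Grignard reagents, with in situ inverse-electron-demand hetero-Diels–Alder trapping by a chiral enol ether. The one new ring, the dihydropyran acetal, closes by an intermolecular, concerted but asynchronous endo [4+2] cycloaddition in which the terminal carbon of the vinyl ether bonds to the exocyclic carbon and O5 bonds to the acetal carbon. The acetal centre is set by the auxiliary, whose phenyl group on the neighbouring ring carbon screens one face of the s-trans vinyl ether so that the quinone methide takes the other; the benzylic (R) centre follows from that face together with the endo alkoxy orientation and the E geometry (pentyl outside, turned away from the magnesium-bound O5), which place pentyl cis to OR*, the remote C2/C3 centres exerting no useful bias. The step needs aldehyde-over-ketone chemoselectivity (1.05 equiv of Grignard at −78 °C), cycloaddition faster than the [1,5]-hydrogen shift to a styrene (secured by the excess of vinyl ether and the electron-poor, C4-acyl-activated heterodiene) and no enolisation at C3 (low temperature, buffered quench).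

Step 11
Reactants: 20
Product: 22 C7 phenol with prenyl on C8 (acetal ring and auxiliary unchanged), via ortho-dienone 21 (not isolated)
Conditions: PhMe, 110 °C
Reagents that add atoms: none
Why: Aromatic Claisen rearrangement ([3,3]-sigmatropic shift) of the aryl 1,1-dimethylallyl ether; C6 is fully substituted, so the allyl unit arrives with allylic transposition at C8 as a prenyl group and dienone 21 tautomerises to the phenol, while the neutral medium leaves the acetal and the cis-chromanone alone.

Step 12
Reactants: 22
Product: 23 C7 methyl ether of 22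
Conditions: TMSCHN2 (2 equiv), MeOH/PhMe (1:4), rt
Reagents that add atoms: trimethylsilyldiazomethane, C[Si](C)(C)C=[N+]=[N-]
Why: O-methylation of the acidic C7 phenol (a vinylogous acid through the C4 carbonyl) by proton transfer to the diazoalkane and SN2 capture of the diazonium ion, a base-free method that cannot epimerise C3; no other acidic OH is present.

Step 13
Reactants: 23
Product: 24 lactol (2-hydroxy-4-pentyl dihydropyran on O5/C6; both anomers)
Conditions: TsOH·H2O (10 mol %), THF/H2O (4:1), 40 °C
Reagents that add atoms: water, O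
Why: Acid-catalysed hydrolysis of the mixed aryl alkyl acetal through the cyclic oxocarbenium ion; alcohol 14 is released unchanged for recovery, the benzylic centre is not involved, and with C7 methylated no phenol lies ortho to the prenyl group that could close a chroman ring.

Step 14
Reactants: 24
Product: 26 (3R)-3-[(2S,3R)-5-hydroxy-7-methoxy-2,3-dimethyl-8-(3-methylbut-2-enyl)-4-oxochroman-6-yl]octanoic acid, via hydroxy aldehyde 25 (not isolated)
Conditions: NaClO2 (3 equiv), NaH2PO4 (4 equiv), 2-methylbut-2-ene (30 equiv), t-BuOH/H2O, 0 °C to rt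
Reagents that add atoms: sodium chlorite, [Na+].[O-]Cl=O
Why: Pinnick oxidation of the open-chain hydroxy aldehyde 25 that is in equilibrium with the lactol, which gives the acid directly and avoids a basic lactone opening that would endanger the cis C3 centre; 2-methylbut-2-ene scavenges HOCl to protect the prenyl alkene and the phenol, and the freed C5-OH is held by the hydrogen bond to C4=O, which disfavours relactonisation.

Compound list
1 | phloroglucinol (benzene-1,3,5-triol) | Oc1cc(O)cc(O)c1 | starting material
2 | tigloyl chloride, (E)-2-methylbut-2-enoyl chloride | C/C=C(\C)C(=O)Cl | starting material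
3 | (E)-2-methyl-1-(2,4,6-trihydroxyphenyl)but-2-en-1-one | C/C=C(\C)C(=O)c1c(O)cc(O)cc1O | intermediate
4 | (2S,3R)-5,7-dihydroxy-2,3-dimethylchroman-4-one (cis) | Oc1cc(O)c2c(c1)O[C@@H](C)[C@@H](C)C2=O | intermediate
5 | (2S,3R)-5-hydroxy-2,3-dimethyl-7-(triisopropylsilyloxy)chroman-4-one | CC(C)[Si](Oc1cc(O)c2c(c1)O[C@@H](C)[C@@H](C)C2=O)(C(C)C)C(C)C | intermediate
6 | (2S,3R)-6-[chloro(methoxy)methyl]-5-hydroxy-2,3-dimethyl-7-(triisopropylsilyloxy)chroman-4-one (titanium-bound in the flask, drawn as the phenol; not isolated) | COC(Cl)c1c(O)c2c(cc1O[Si](C(C)C)(C(C)C)C(C)C)O[C@@H](C)[C@@H](C)C2=O | intermediate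
7 | (2S,3R)-6-formyl-5-hydroxy-2,3-dimethyl-7-(triisopropylsilyloxy)chroman-4-one | O=Cc1c(O)c2c(cc1O[Si](C(C)C)(C(C)C)C(C)C)O[C@@H](C)[C@@H](C)C2=O | intermediate
8 | (2S,3R)-6-formyl-5,7-dihydroxy-2,3-dimethylchroman-4-one | O=Cc1c(O)c2c(cc1O)O[C@@H](C)[C@@H](C)C2=O | intermediate
9 | 2-methylbut-3-en-2-ol | CC(C)(O)C=C | starting material
10 | lithium 2-methylbut-3-en-2-olate (not isolated) | [Li+].CC(C)([O-])C=C | intermediate
11 | tert-butyl 2-methylbut-3-en-2-yl carbonate | CC(C)(C)OC(=O)OC(C)(C)C=C | intermediate
12 | (2S,3R)-6-formyl-5-hydroxy-2,3-dimethyl-7-(2-methylbut-3-en-2-yloxy)chroman-4-one | O=Cc1c(O)c2c(cc1OC(C)(C)C=C)O[C@@H](C)[C@@H](C)C2=O | intermediate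
13 | (2S,3R)-5-(tert-butoxycarbonyloxy)-6-formyl-2,3-dimethyl-7-(2-methylbut-3-en-2-yloxy)chroman-4-one | O=Cc1c(OC(=O)OC(C)(C)C)c2c(cc1OC(C)(C)C=C)O[C@@H](C)[C@@H](C)C2=O | intermediate
14 | (1S,2R)-trans-2-phenylcyclohexanol | O[C@H]1CCCC[C@@H]1c1ccccc1 | starting material
15 | (1S,2R)-trans-2-phenylcyclohexyl vinyl ether | C=CO[C@H]1CCCC[C@@H]1c1ccccc1 | intermediate
16 | pentylmagnesium bromide | CCCCC[Mg]Br | starting material
17 | bromomagnesium alkoxide of the C6 1-hydroxyhexyl adduct of 13 (both carbinol epimers; not isolated) | CCCCCC(O[Mg]Br)c1c(OC(=O)OC(C)(C)C)c2c(cc1OC(C)(C)C=C)O[C@@H](C)[C@@H](C)C2=O | intermediate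
18 | bromomagnesium C5 phenoxide carrying 1-(tert-butoxycarbonyloxy)hexyl on C6 (not isolated) | CCCCCC(OC(=O)OC(C)(C)C)c1c(O[Mg]Br)c2c(cc1OC(C)(C)C=C)O[C@@H](C)[C@@H](C)C2=O | intermediate
19 | (E)-ortho-quinone methide, (2S,3R)-6-hexylidene-2,3-dimethyl-7-(2-methylbut-3-en-2-yloxy)-2,3-dihydrochromene-4,5-dione, pentyl anti to C5=O (not isolated) | CCCCC/C=C1/C(=O)C2=C(C=C1OC(C)(C)C=C)O[C@@H](C)[C@@H](C)C2=O | intermediate
20 | cycloadduct: (2S,3R)-2,3-dimethyl-7-(2-methylbut-3-en-2-yloxy)chroman-4-one with O5 and C6 bridged as O5–CH(OR*)–CH2–CH(pentyl)–C6; (R) at the pentyl carbon, (R) at the acetal carbon, pentyl cis to OR*; R* = (1S,2R)-trans-2-phenylcyclohexyl | CCCCC[C@@H]1C[C@H](O[C@H]4CCCC[C@@H]4c4ccccc4)Oc2c1c(OC(C)(C)C=C)cc3c2C(=O)[C@H](C)[C@H](C)O3 | intermediate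
21 | ortho-dienone from 20: C7 ketone, C8 sp3 carbon carrying H and prenyl (both C8 epimers), C5=C6 and C4a=C8a double bonds (not isolated) | CCCCC[C@@H]1C[C@H](O[C@H]4CCCC[C@@H]4c4ccccc4)OC2=C1C(=O)C(CC=C(C)C)C3=C2C(=O)[C@H](C)[C@H](C)O3 | intermediate
22 | Claisen product: as 20 but with C7-OH and 3-methylbut-2-enyl on C8 | CCCCC[C@@H]1C[C@H](O[C@H]4CCCC[C@@H]4c4ccccc4)Oc2c1c(O)c(CC=C(C)C)c3c2C(=O)[C@H](C)[C@H](C)O3 | intermediate
23 | C7 methyl ether of 22 | CCCCC[C@@H]1C[C@H](O[C@H]4CCCC[C@@H]4c4ccccc4)Oc2c1c(OC)c(CC=C(C)C)c3c2C(=O)[C@H](C)[C@H](C)O3 | intermediate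
24 | lactol: as 23 but with OH in place of OR* at the acetal carbon (both anomers), (R) at the pentyl carbon | CCCCC[C@@H]1CC(O)Oc2c1c(OC)c(CC=C(C)C)c3c2C(=O)[C@H](C)[C@H](C)O3 | intermediate
25 | (2S,3R)-5-hydroxy-7-methoxy-2,3-dimethyl-8-(3-methylbut-2-enyl)-6-[(3R)-1-oxooctan-3-yl]chroman-4-one (not isolated) | CCCCC[C@H](CC=O)c1c(O)c2c(c(CC=C(C)C)c1OC)O[C@@H](C)[C@@H](C)C2=O | intermediate
26 | (3R)-3-[(2S,3R)-5-hydroxy-7-methoxy-2,3-dimethyl-8-(3-methylbut-2-enyl)-4-oxochroman-6-yl]octanoic acid | CCCCC[C@H](CC(=O)O)c1c(O)c2c(c(CC=C(C)C)c1OC)O[C@@H](C)[C@@H](C)C2=O | target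

Total step count: 14 (12 in the main line, plus steps 6 and 9 for reagents 11 and 15).
Longest linear sequence: 12 steps from phloroglucinol (steps 1–5, 7, 8, 10–14).

Steps most likely to fail

Step 10. Stereocontrol at the exocyclic carbon may be lost. The C7 tertiary ether flanks C6 and can erode the E geometry of the quinone methide, or the auxiliary may discriminate the vinyl ether faces poorly, so that both benzylic epimers form; prolonged warming with the magnesium tert-butoxide by-product could also epimerise C3. The fallback gives up auxiliary control and relies on the C2/C3 centres for separation. It sets out from 13 and 16 and runs the same cascade (via 17 to 19) with achiral ethyl vinyl ether. The cis 2-ethoxy-4-pentyl adduct should form as two benzylic epimers which, being diastereomers, are separated by chromatography into the (2R,4R) adduct F1 and its (2S,4S) epimer F2. F1 is then heated (PhMe, 110 °C) through ortho-dienone F3 to phenol F4, methylated with TMSCHN2 to methyl ether F5 and hydrolysed (TsOH, aqueous THF) to lactol 24, where the route resumes.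

Step 2. Enantioselectivity or cis selectivity of the ring closure may be insufficient, for example because the free para phenol pairs with the alkaloid or the cis product drifts towards trans. The fallback replaces asymmetric catalysis by resolution. It sets out from 3, which is closed with an achiral amine (quinuclidine, PhCl, rt) to the racemic cis-chromanone, that is 4 together with its enantiomer, (2R,3S)-5,7-dihydroxy-2,3-dimethylchroman-4-one F6. After removal of any trans isomer the two are separated by preparative chromatography on a chiral stationary phase, and the route continues from 4.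

Step 4. Formylation may occur at C8 instead of C6, or the silyl ether may be lost under TiCl4 so that O7 starts to direct. The fallback is a boron-templated ortho-hydroxymethylation followed by oxidation. It sets out from 5, which with PhB(OH)2 and paraformaldehyde (cat. EtCO2H, PhMe, 90 °C, removal of water) should give benzodioxaborin F7, in which boron bridges O5 and the new C6 methylene and so fixes the regiochemistry. Exchange with propane-1,3-diol frees the 6-hydroxymethyl phenol F8, and MnO2 (CH2Cl2, rt) oxidises the benzylic alcohol to aldehyde 7, where the route resumes.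

Further compounds
F1 | step 10 | (2R,4R)-cis 2-ethoxy analogue of 20 (OEt in place of OR*) | CCCCC[C@@H]1C[C@H](OCC)Oc2c1c(OC(C)(C)C=C)cc3c2C(=O)[C@H](C)[C@H](C)O3
F2 | step 10 | (2S,4S)-cis 2-ethoxy adduct, the benzylic epimer series of F1 | CCCCC[C@H]1C[C@@H](OCC)Oc2c1c(OC(C)(C)C=C)cc3c2C(=O)[C@H](C)[C@H](C)O3
F3 | step 10 | ortho-dienone from F1 (C7 ketone, C8 carrying H and prenyl, both C8 epimers) | CCCCC[C@@H]1C[C@H](OCC)OC2=C1C(=O)C(CC=C(C)C)C3=C2C(=O)[C@H](C)[C@H](C)O3
F4 | step 10 | C7 phenol with prenyl on C8, 2-ethoxy series | CCCCC[C@@H]1C[C@H](OCC)Oc2c1c(O)c(CC=C(C)C)c3c2C(=O)[C@H](C)[C@H](C)O3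
F5 | step 10 | C7 methyl ether of F4 | CCCCC[C@@H]1C[C@H](OCC)Oc2c1c(OC)c(CC=C(C)C)c3c2C(=O)[C@H](C)[C@H](C)O3
F6 | step 2 | (2R,3S)-5,7-dihydroxy-2,3-dimethylchroman-4-one | Oc1cc(O)c2c(c1)O[C@H](C)[C@H](C)C2=O
F7 | step 4 | 2-phenyl-4H-1,3,2-benzodioxaborin spanning O5 and C6 of 5 (B–O5, B–O–CH2–C6) | C1OB(c4ccccc4)Oc2c1c(O[Si](C(C)C)(C(C)C)C(C)C)cc3c2C(=O)[C@H](C)[C@H](C)O3
F8 | step 4 | (2S,3R)-5-hydroxy-6-(hydroxymethyl)-2,3-dimethyl-7-(triisopropylsilyloxy)chroman-4-one | OCc1c(O)c2c(cc1O[Si](C(C)C)(C(C)C)C(C)C)O[C@@H](C)[C@@H](C)C2=O
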